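**Plan**

1. The target is the (2S,2''S)-biflavanone in which C3' (ring B of unit 1, the 5-hydroxy-7-methoxyflavanone) is bonded to C6'' (ring A of unit 2, the 5''-hydroxy-7''-methoxyflavanone with the 4'''-hydroxyphenyl ring).
2. Retrosynthetic cuts, in order: the acetyl cap on O4'''; C2–C1' of unit 1 (asymmetric conjugate arylation of a chromone); O1''–C2'' and C4''–C4a'' together (ring C of unit 2, a one-flask [3+3] annulation of a phenol with a chiral β-hydroxy nitrile); the phenol C–O bond (C–H borylation/oxidation); the biaryl bond C3'–C6'' (Suzuki–Miyaura).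
3. Forward: biaryl, then the 4-aryl-3,5-dimethoxyphenol, then ring C of unit 2 (key step), then Cl-to-B exchange, then BCl3 (frees O5''–H and the boronic acid), then unit 1 attached as an intact chromone, then deacetylation.
4. Enabling feature: ring A of unit 2 (C4a''–C8a'') is a phloroglucinol ring. In its precursor the two carbons ortho to the only free OH (future C4a'' and C8'') are equivalent and each lies between two oxygen-bearing carbons, and the para carbon (future C6'') carries the aryl group. O1''/C4a'' therefore act as an O,C-1,3-dinucleophile that can give only the 6''-aryl-5'',7''-dioxygenated ring, and the peri relation of O5'' to C4''=O later singles out the 5''-OMe.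
5. Stereochemistry: C2'' comes from an (R)-carbinol (Ru-catalysed transfer hydrogenation) that is inverted in the Mitsunobu stage. C2 is set by a chiral pyridine-oxazoline palladium catalyst.
6. The p-anisylic, acid-labile C2–O1 ether of unit 1 is made last, and C2'' carries an electron-poor 4-acetoxyphenyl ring through all acid stages.

Key step: step 5

Remark: the sense of induction of the t-BuPyOx–palladium catalyst on chromones is taken to follow that on cyclic enones, where the (S)-ligand gives the (R)-adduct; the (R)-ligand is therefore written for the 2S product.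
Remark: the C3'–C6'' axis bears three small ortho groups and is treated as freely rotating, so no axial descriptor is assigned; the four starting materials are taken as commercial.

**Route**

Step 1
Reactants: 1 2-iodo-1,3-dimethoxybenzene; 2 (5-chloro-2-methoxyphenyl)boronic acid
Product: 3 2-(5-chloro-2-methoxyphenyl)-1,3-dimethoxybenzene
Conditions: Pd(dppf)Cl2 (cat.), K3PO4, 1,4-dioxane/H2O, 90 °C
Reagents that add atoms: none
Why: Suzuki–Miyaura coupling, in which zerovalent palladium with the dppf ligand inserts into the C–I bond far faster than into the electron-rich C–Cl bond, so the tri-ortho-substituted biaryl should form with the chloride kept as the later boron handle and no stereocentre is created.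

Step 2
Reactants: 3 2-(5-chloro-2-methoxyphenyl)-1,3-dimethoxybenzene
Product: 5 4-(5-chloro-2-methoxyphenyl)-3,5-dimethoxyphenol, via pinacol boronate 4 (not isolated)
Conditions: [Ir(OMe)(cod)]2 (cat.), 4,4'-di-tert-butyl-2,2'-bipyridine, B2pin2, THF, 80 °C; then KHSO5 (as 2KHSO5·KHSO4·K2SO4), acetone/H2O, rt
Reagents that add atoms: potassium peroxymonosulfate, [K+].[O-]S(=O)(=O)OO
Why: Sterically controlled iridium-catalysed C–H borylation followed by oxidation of the C–B bond should place oxygen only para to the biaryl bond, because that C–H of the 2,6-dimethoxyphenyl ring is the only aryl C–H without an ortho substituent (all others are ortho to OMe, Cl or aryl).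

Step 3
Reactants: 6 3-(4-hydroxyphenyl)-3-oxopropanenitrile
Product: 7 4-(2-cyanoacetyl)phenyl acetate
Conditions: Ac2O (1.05 equiv), pyridine, CH2Cl2, 0 °C
Reagents that add atoms: acetic anhydride, CC(=O)OC(C)=O
Why: Chemoselective O-acylation of the phenol (any enol acetate of the keto nitrile is hydrolysed on work-up) removes the nucleophilic OH before the Mitsunobu stage and makes the aryl ring electron-poor for step 5.

Step 4
Reactants: 7 4-(2-cyanoacetyl)phenyl acetate
Product: 8 4-[(1R)-2-cyano-1-hydroxyethyl]phenyl acetate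
Conditions: RuCl[(R,R)-TsDPEN](p-cymene) (cat.), HCO2H/Et3N (5:2), CH2Cl2, rt
Reagents that add atoms: none
Why: Asymmetric transfer hydrogenation of an aryl ketone (Noyori–Ikariya type), in which the (R,R)-catalyst should deliver hydride to the face that gives the (R)-carbinol (aryl as the large group, CH2CN as the small one, as with aryl methyl ketones), and this carbon becomes C2''.

Step 5
Reactants: 5 4-(5-chloro-2-methoxyphenyl)-3,5-dimethoxyphenol; 8 4-[(1R)-2-cyano-1-hydroxyethyl]phenyl acetate
Product: 11 4-[(2S)-6-(5-chloro-2-methoxyphenyl)-5,7-dimethoxy-4-oxo-3,4-dihydro-2H-chromen-2-yl]phenyl acetate, via ether nitrile 9 (not isolated), via cyclic ketimine 10 (not isolated)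
Conditions: PPh3, DIAD, CH2Cl2, 0 °C → rt; then CF3SO3H, CF3CO2H, 0 °C → rt; then H2O, 40 °C
Reagents that add atoms: water, O
Why: In the first stage the phenoxide of 5, formed by the PPh3–DIAD betaine, displaces the alkoxyphosphonium group of 8 by SN2 at the benzylic carbon (Mitsunobu reaction), which forms O1''–C2'' with inversion and turns the (R)-carbinol into (2''S) in ether 9; in the second stage CF3SO3H turns the nitrile into a nitrilium ion that acylates the ring carbon ortho to the ether oxygen (Houben–Hoesch reaction), which forms C4''–C4a'', and water hydrolyses ketiminium 10 to the ketone. The closest known reaction types are the Mitsunobu aryl ether synthesis from benzylic β-hydroxy nitriles and amides and the acid-mediated cyclisation of 3-aryloxypropanenitriles to chroman-4-ones. Ring C of unit 2 is closed by a 6-exo-dig electrophilic aromatic substitution, the C≡N bond staying outside the new ring. The one new stereocentre, C2'', is controlled only by the configuration of 8 and the SN2 inversion, so it does not depend on any other element of the substrate. The step needs O- over C-alkylation and substitution over ionisation or elimination, which the phosphonium–phenoxide ion pair and the electron-poor 4-acetoxyphenyl and β-cyano groups (both destabilise a benzylic cation at C2'' in the Mitsunobu and in the acid stage) should secure. It also needs a single site of C-acylation, which is secured because the two ortho carbons of 5 are equivalent, the para carbon carries the aryl group and no second free OH is present.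

Step 6
Reactants: 11 4-[(2S)-6-(5-chloro-2-methoxyphenyl)-5,7-dimethoxy-4-oxo-3,4-dihydro-2H-chromen-2-yl]phenyl acetate
Product: 12 4-[(2S)-5,7-dimethoxy-6-[2-methoxy-5-(4,4,5,5-tetramethyl-1,3,2-dioxaborolan-2-yl)phenyl]-4-oxo-3,4-dihydro-2H-chromen-2-yl]phenyl acetate
Conditions: Pd2(dba)3 (cat.), XPhos, B2pin2, KOAc, 1,4-dioxane, 100 °C
Reagents that add atoms: bis(pinacolato)diboron, CC1(C)OB(OC1(C)C)B1OC(C)(C)C(C)(C)O1
Why: Miyaura borylation, in which the bulky biarylphosphine enables oxidative addition of the electron-rich aryl chloride and KOAc in aprotic dioxane is too weak a base to enolise the flavanone (no retro-oxa-Michael opening, C2'' untouched) or to cleave the aryl acetate.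

Step 7
Reactants: 12 4-[(2S)-5,7-dimethoxy-6-[2-methoxy-5-(4,4,5,5-tetramethyl-1,3,2-dioxaborolan-2-yl)phenyl]-4-oxo-3,4-dihydro-2H-chromen-2-yl]phenyl acetate
Product: 14 {3-[(2S)-2-(4-acetoxyphenyl)-5-hydroxy-7-methoxy-4-oxo-3,4-dihydro-2H-chromen-6-yl]-4-methoxyphenyl}boronic acid, via bis(dichloroboryl) species 13 (not isolated)
Conditions: BCl3 (excess), CH2Cl2, −78 → 0 °C; then H2O, 0 °C
Reagents that add atoms: water, O
Why: Chelation-controlled ether cleavage, in which BCl3 bound to C4''=O should cleave only the peri 5''-OMe through a six-membered boron chelate and at the same time exchange the pinacolato group on the aryl boron for chloride (both boron centres are hydrolysed on work-up), while the electron-poor 4-acetoxyphenyl group at C2'' does not support ionisation of the C2''–O1'' bond.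

Step 8
Reactants: 15 5,7-dihydroxy-4H-chromen-4-one
Product: 16 5-hydroxy-7-methoxy-4H-chromen-4-one
Conditions: MeI (1.05 equiv), K2CO3, acetone, rt
Reagents that add atoms: iodomethane, CI
Why: Williamson etherification, in which the 5-OH is held in a hydrogen bond to C4=O and is the less acidic, so one equivalent of MeI should methylate O7 only.

Step 9
Reactants: 14 {3-[(2S)-2-(4-acetoxyphenyl)-5-hydroxy-7-methoxy-4-oxo-3,4-dihydro-2H-chromen-6-yl]-4-methoxyphenyl}boronic acid; 16 5-hydroxy-7-methoxy-4H-chromen-4-one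
Product: 17 4-[(2S)-5-hydroxy-6-{5-[(2S)-5-hydroxy-7-methoxy-4-oxo-3,4-dihydro-2H-chromen-2-yl]-2-methoxyphenyl}-7-methoxy-4-oxo-3,4-dihydro-2H-chromen-2-yl]phenyl acetate
Conditions: Pd(OCOCF3)2 (cat.), (R)-t-BuPyOx, NH4PF6, H2O, ClCH2CH2Cl, 60 °C
Reagents that add atoms: none
Why: Palladium-catalysed asymmetric conjugate addition of an arylboronic acid to a chromone (transmetalation, enantioselective insertion of C2=C3 into the aryl–palladium bond, protonolysis of the enolate), in which the pyridine-oxazoline ligand selects the enone face and should set C2 as S by catalyst control, remote from and independent of C2'', under near-neutral conditions that leave both benzylic C–O bonds alone.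

Step 10
Reactants: 17 4-[(2S)-5-hydroxy-6-{5-[(2S)-5-hydroxy-7-methoxy-4-oxo-3,4-dihydro-2H-chromen-2-yl]-2-methoxyphenyl}-7-methoxy-4-oxo-3,4-dihydro-2H-chromen-2-yl]phenyl acetate
Product: 18 (2S)-5-hydroxy-2-{3-[(2S)-5-hydroxy-2-(4-hydroxyphenyl)-7-methoxy-4-oxo-3,4-dihydro-2H-chromen-6-yl]-4-methoxyphenyl}-7-methoxy-2,3-dihydro-4H-chromen-4-one
Conditions: NH4OAc, MeOH/H2O, rt
Reagents that add atoms: none
Why: Transesterification of an activated aryl ester, in which NH4OAc-mediated methanolysis at neutral pH should cleave the aryl acetate without the basic conditions that open 5-hydroxyflavanones by retro-oxa-Michael reaction, so C2 and C2'' are not epimerised.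

**Compound list**

1 | 2-iodo-1,3-dimethoxybenzene | COc1cccc(OC)c1I | starting material
2 | (5-chloro-2-methoxyphenyl)boronic acid | COc1ccc(Cl)cc1B(O)O | starting material
3 | 2-(5-chloro-2-methoxyphenyl)-1,3-dimethoxybenzene | COc1ccc(Cl)cc1-c1c(OC)cccc1OC | intermediate
4 | 2-[4-(5-chloro-2-methoxyphenyl)-3,5-dimethoxyphenyl]-4,4,5,5-tetramethyl-1,3,2-dioxaborolane (not isolated) | COc1ccc(Cl)cc1-c1c(OC)cc(cc1OC)B1OC(C)(C)C(C)(C)O1 | intermediate
5 | 4-(5-chloro-2-methoxyphenyl)-3,5-dimethoxyphenol | COc1ccc(Cl)cc1-c1c(OC)cc(O)cc1OC | intermediate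
6 | 3-(4-hydroxyphenyl)-3-oxopropanenitrile | N#CCC(=O)c1ccc(O)cc1 | starting material
7 | 4-(2-cyanoacetyl)phenyl acetate | CC(=O)Oc1ccc(cc1)C(=O)CC#N | intermediate
8 | 4-[(1R)-2-cyano-1-hydroxyethyl]phenyl acetate | CC(=O)Oc1ccc(cc1)[C@H](O)CC#N | intermediate
9 | 4-[(1S)-1-[4-(5-chloro-2-methoxyphenyl)-3,5-dimethoxyphenoxy]-2-cyanoethyl]phenyl acetate (not isolated) | CC(=O)Oc1ccc(cc1)[C@H](CC#N)Oc1cc(OC)c(-c2cc(Cl)ccc2OC)c(OC)c1 | intermediate
10 | 4-[(2S)-6-(5-chloro-2-methoxyphenyl)-4-imino-5,7-dimethoxy-3,4-dihydro-2H-chromen-2-yl]phenyl acetate (formed as its triflate salt, not isolated) | CC(=O)Oc1ccc(cc1)[C@@H]1CC(=N)c2c(OC)c(-c3cc(Cl)ccc3OC)c(OC)cc2O1 | intermediate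
11 | 4-[(2S)-6-(5-chloro-2-methoxyphenyl)-5,7-dimethoxy-4-oxo-3,4-dihydro-2H-chromen-2-yl]phenyl acetate | CC(=O)Oc1ccc(cc1)[C@@H]1CC(=O)c2c(OC)c(-c3cc(Cl)ccc3OC)c(OC)cc2O1 | intermediate
12 | 4-[(2S)-5,7-dimethoxy-6-[2-methoxy-5-(4,4,5,5-tetramethyl-1,3,2-dioxaborolan-2-yl)phenyl]-4-oxo-3,4-dihydro-2H-chromen-2-yl]phenyl acetate | CC(=O)Oc1ccc(cc1)[C@@H]1CC(=O)c2c(OC)c(-c3cc(B4OC(C)(C)C(C)(C)O4)ccc3OC)c(OC)cc2O1 | intermediate
13 | 4-[(2S)-5-(dichloroboryloxy)-6-[5-(dichloroboryl)-2-methoxyphenyl]-7-methoxy-4-oxo-3,4-dihydro-2H-chromen-2-yl]phenyl acetate (not isolated) | CC(=O)Oc1ccc(cc1)[C@@H]1CC(=O)c2c(OB(Cl)Cl)c(-c3cc(B(Cl)Cl)ccc3OC)c(OC)cc2O1 | intermediate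
14 | {3-[(2S)-2-(4-acetoxyphenyl)-5-hydroxy-7-methoxy-4-oxo-3,4-dihydro-2H-chromen-6-yl]-4-methoxyphenyl}boronic acid | CC(=O)Oc1ccc(cc1)[C@@H]1CC(=O)c2c(O)c(-c3cc(B(O)O)ccc3OC)c(OC)cc2O1 | intermediate
15 | 5,7-dihydroxy-4H-chromen-4-one | O=c1ccoc2cc(O)cc(O)c12 | starting material
16 | 5-hydroxy-7-methoxy-4H-chromen-4-one | COc1cc(O)c2c(c1)occc2=O | intermediate
17 | 4-[(2S)-5-hydroxy-6-{5-[(2S)-5-hydroxy-7-methoxy-4-oxo-3,4-dihydro-2H-chromen-2-yl]-2-methoxyphenyl}-7-methoxy-4-oxo-3,4-dihydro-2H-chromen-2-yl]phenyl acetate | COc1cc(O)c2c(c1)O[C@H](c1ccc(OC)c(-c3c(OC)cc4c(c3O)C(=O)C[C@@H](c3ccc(OC(C)=O)cc3)O4)c1)CC2=O | intermediate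
18 | (2S)-5-hydroxy-2-{3-[(2S)-5-hydroxy-2-(4-hydroxyphenyl)-7-methoxy-4-oxo-3,4-dihydro-2H-chromen-6-yl]-4-methoxyphenyl}-7-methoxy-2,3-dihydro-4H-chromen-4-one | COc1cc(O)c2c(c1)O[C@H](c1ccc(OC)c(-c3c(OC)cc4c(c3O)C(=O)C[C@@H](c3ccc(O)cc3)O4)c1)CC2=O | target

**Step count**

Total: 10 steps. Longest linear sequence: 7 steps (1, 2, 5, 6, 7, 9, 10); steps 3–4 and step 8 are side branches.

**Steps most likely to fail, with fallbacks**

Step 5. The β-hydroxy nitrile may dehydrate to the cinnamonitrile in the Mitsunobu stage, the acetyl group may transfer to the phenoxide, or the new benzylic C–O bond may ionise in the acid stage (loss of the ether or of its configuration). The fallback builds the pyranone ring on the phenol first and sets C2'' by catalyst-controlled C–C bond formation. It sets out from 5: Friedel–Crafts C-acetylation (Ac2O, BF3·OEt2; the two ortho carbons are equivalent) should give 1-[3-(5-chloro-2-methoxyphenyl)-6-hydroxy-2,4-dimethoxyphenyl]ethan-1-one F1. Condensation with N,N-dimethylformamide dimethyl acetal should give (E)-1-[3-(5-chloro-2-methoxyphenyl)-6-hydroxy-2,4-dimethoxyphenyl]-3-(dimethylamino)prop-2-en-1-one F2, which HCl should cyclise to 6-(5-chloro-2-methoxyphenyl)-5,7-dimethoxy-4H-chromen-4-one F3. Conjugate addition of (4-acetoxyphenyl)boronic acid with Pd(OCOCF3)2 and (R)-t-BuPyOx, as in step 9, should then give 11, where the fallback rejoins the route.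

Step 9. The cationic palladium catalyst may be sequestered by O,O-chelation to the two peri-hydroxy ketone units, and the electron-rich boronic acid may protodeboronate before it inserts. The fallback caps both chelating hydroxyls before the coupling. It sets out from 14 and 16: acetylation of 14 (Ac2O, pyridine) should give {3-[(2S)-5-acetoxy-2-(4-acetoxyphenyl)-7-methoxy-4-oxo-3,4-dihydro-2H-chromen-6-yl]-4-methoxyphenyl}boronic acid F4, and acetylation of 16 (Ac2O, pyridine, 4-dimethylaminopyridine) should give 7-methoxy-4-oxo-4H-chromen-5-yl acetate F5. The same palladium-catalysed addition should give the triacetate of the target F6, and methanolysis under the conditions of step 10 should remove all three acetates and give 18, where the fallback rejoins the route.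

Step 7. Exchange of the pinacolato group may be incomplete, HCl may protodeboronate the aryl–boron bond para to OMe, and the acetate may be partly lost. The fallback separates the two tasks and changes their order. It sets out from 11: BCl3 (−78 → 0 °C) should cleave only the 5''-OMe and give 4-[(2S)-6-(5-chloro-2-methoxyphenyl)-5-hydroxy-7-methoxy-4-oxo-3,4-dihydro-2H-chromen-2-yl]phenyl acetate F7. Miyaura borylation as in step 6 should give 4-[(2S)-5-hydroxy-7-methoxy-6-[2-methoxy-5-(4,4,5,5-tetramethyl-1,3,2-dioxaborolan-2-yl)phenyl]-4-oxo-3,4-dihydro-2H-chromen-2-yl]phenyl acetate F8. Transesterification with methylboronic acid (dilute HCl, acetone/H2O) should remove the pinacol as its volatile methylboronate and give 14, where the fallback rejoins the route.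

**Further compounds**

F1 | step 5 | 1-[3-(5-chloro-2-methoxyphenyl)-6-hydroxy-2,4-dimethoxyphenyl]ethan-1-one | CC(=O)c1c(O)cc(OC)c(-c2cc(Cl)ccc2OC)c1OC
F2 | step 5 | (E)-1-[3-(5-chloro-2-methoxyphenyl)-6-hydroxy-2,4-dimethoxyphenyl]-3-(dimethylamino)prop-2-en-1-one | CN(C)/C=C/C(=O)c1c(O)cc(OC)c(-c2cc(Cl)ccc2OC)c1OC
F3 | step 5 | 6-(5-chloro-2-methoxyphenyl)-5,7-dimethoxy-4H-chromen-4-one | COc1cc2occc(=O)c2c(OC)c1-c1cc(Cl)ccc1OC
F4 | step 9 | {3-[(2S)-5-acetoxy-2-(4-acetoxyphenyl)-7-methoxy-4-oxo-3,4-dihydro-2H-chromen-6-yl]-4-methoxyphenyl}boronic acid | CC(=O)Oc1ccc(cc1)[C@@H]1CC(=O)c2c(OC(C)=O)c(-c3cc(B(O)O)ccc3OC)c(OC)cc2O1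
F5 | step 9 | 7-methoxy-4-oxo-4H-chromen-5-yl acetate | COc1cc(OC(C)=O)c2c(c1)occc2=O
F6 | step 9 | 4-[(2S)-5-acetoxy-6-{5-[(2S)-5-acetoxy-7-methoxy-4-oxo-3,4-dihydro-2H-chromen-2-yl]-2-methoxyphenyl}-7-methoxy-4-oxo-3,4-dihydro-2H-chromen-2-yl]phenyl acetate | COc1cc(OC(C)=O)c2c(c1)O[C@H](c1ccc(OC)c(-c3c(OC)cc4c(c3OC(C)=O)C(=O)C[C@@H](c3ccc(OC(C)=O)cc3)O4)c1)CC2=O
F7 | step 7 | 4-[(2S)-6-(5-chloro-2-methoxyphenyl)-5-hydroxy-7-methoxy-4-oxo-3,4-dihydro-2H-chromen-2-yl]phenyl acetate | CC(=O)Oc1ccc(cc1)[C@@H]1CC(=O)c2c(O)c(-c3cc(Cl)ccc3OC)c(OC)cc2O1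
F8 | step 7 | 4-[(2S)-5-hydroxy-7-methoxy-6-[2-methoxy-5-(4,4,5,5-tetramethyl-1,3,2-dioxaborolan-2-yl)phenyl]-4-oxo-3,4-dihydro-2H-chromen-2-yl]phenyl acetate | CC(=O)Oc1ccc(cc1)[C@@H]1CC(=O)c2c(O)c(-c3cc(B4OC(C)(C)C(C)(C)O4)ccc3OC)c(OC)cc2O1
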